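**Retrosynthetic overview**
- The target comes from the 18-hydroxy methyl ester by ester hydrolysis and O-acetylation (labdane numbering).
- Both rings form in one cascade from an acyclic epoxy-diene allylsilane: ring A first (C4–C5, with C4 set by inversion at an enantiopure 2,2-disubstituted oxirane), then ring B (C9–C10); allylsilane termination gives the 8(17)-methylene.
- The acyclic precursor comes from two Pd-catalysed Negishi couplings on a gem-dichloroalkene: C7–C8 (trans-selective union of the two halves, the key convergent bond, which fixes the alkene geometry that becomes C9), then C8–C17 (CH2SiMe3).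
- The western half comes from a B-alkyl Suzuki coupling (C1–C10) of (R)-2-allyl-2-methyloxirane, made from (S)-2-methylglycidol, with (E)-4-iodopent-3-en-1-ol, made from pent-3-yn-1-ol.
- The eastern half comes from carbocupration of methyl but-2-ynoate with butenyl Grignard, CuH asymmetric 1,4-reduction (sets C13), ozonolysis and dichloromethylenation.

Assumptions: positions are given in labdane numbering (C18 = CH2OAc carbon, C17 = exocyclic CH2), the target being (4R,5R,9S,10R,13S); commercial (S)-2-methylglycidol 1 is taken at ≥98% ee; the DTBM-SEGPHOS antipode in step 7 is the one that gives the 3S ester (to be confirmed by rotation on the first run).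

**Step 1**
Reactants: 1 [(2S)-2-methyloxiran-2-yl]methanol
Product: 2 [(2R)-2-methyloxiran-2-yl]methyl 4-methylbenzenesulfonate
Conditions: TsCl, Et3N, DMAP (cat.), CH2Cl2, 0 °C
Reagents that add atoms: p-toluenesulfonyl chloride, Cc1ccc(cc1)S(=O)(=O)Cl
Why: Standard O-sulfonylation of the primary alcohol, in which no bond to the quaternary stereocentre is touched (only its CIP descriptor changes from S to R).

**Step 2**
Reactants: 2 [(2R)-2-methyloxiran-2-yl]methyl 4-methylbenzenesulfonate
Product: 4 (2R)-2-methyl-2-(prop-2-en-1-yl)oxirane, via tosyloxy alkoxide 3 (not isolated)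
Conditions: CH2=CHMgBr, CuI (10 mol %), THF, −40 to −20 °C; then 2 M aq NaOH, 23 °C
Reagents that add atoms: vinylmagnesium bromide, C=C[Mg]Br
Why: Copper-catalysed Grignard opening of the epoxide at its CH2 terminus (faster than SN2 at the neopentyl-type tosylate) gives alkoxide 3, whose Williamson-type 3-exo-tet closure onto the CH2OTs carbon rebuilds the oxirane on the other arm, so the stereocentre is carried over with no bond to it broken.

**Step 3**
Reactants: 5 pent-3-yn-1-ol
Product: 7 (3E)-4-iodopent-3-en-1-ol, via alkenylzirconocene 6 (not isolated)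
Conditions: Cp2Zr(H)Cl (2.3 equiv), THF, 23→40 °C; I2, 0 °C
Reagents that add atoms: iodine, II
Why: Syn hydrozirconation (Schwartz reagent, the first equivalent being consumed by the hydroxyl group) with equilibration of zirconium to the less hindered methyl-bearing alkyne carbon, followed by iodinolysis with retention, gives the (E)-2-iodoalkene.

**Step 4**
Reactants: 4 (2R)-2-methyl-2-(prop-2-en-1-yl)oxirane; 7 (3E)-4-iodopent-3-en-1-ol
Product: 9 (3E)-4-methyl-7-[(2R)-2-methyloxiran-2-yl]hept-3-en-1-ol, via alkylborane 8 (not isolated)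
Conditions: 4, 9-BBN-H, THF, 0→23 °C; then 7, Pd(dppf)Cl2 (5 mol %), AsPh3, K3PO4 (3 M aq), DMF, 23 °C
Reagents that add atoms: none
Why: Anti-Markovnikov hydroboration of the terminal alkene and B-alkyl Suzuki–Miyaura coupling with retention of the alkenyl iodide geometry form C1–C10 as the (E)-trisubstituted alkene under basic conditions that the oxirane tolerates.

**Step 5**
Reactants: 9 (3E)-4-methyl-7-[(2R)-2-methyloxiran-2-yl]hept-3-en-1-ol
Product: 10 (2R)-2-[(4E)-7-iodo-4-methylhept-4-en-1-yl]-2-methyloxirane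
Conditions: I2, PPh3, imidazole, CH2Cl2, 0 °C
Reagents that add atoms: iodine, II
Why: Appel-type iodination of the primary homoallylic alcohol under imidazole buffering, which leaves the epoxide and the alkene untouched.

**Step 6**
Reactants: 11 methyl but-2-ynoate; 12 but-3-en-1-ylmagnesium bromide
Product: 15 methyl (2E)-3-methylhepta-2,6-dienoate, via butenylcopper 13 (not isolated), via alkenylcopper 14 (not isolated)
Conditions: 12, CuI (1.05 equiv), THF, −40 °C; 11, −78 °C; MeOH, −78 °C
Reagents that add atoms: none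
Why: Syn carbocupration of the ynoate at −78 °C and protonation of the alkenylcopper with retention give the geometrically pure (2E)-enoate with the butenyl chain trans to the ester.

**Step 7**
Reactants: 15 methyl (2E)-3-methylhepta-2,6-dienoate
Product: 16 methyl (3S)-3-methylhept-6-enoate
Conditions: Cu(OAc)2·H2O (2 mol %), (R)-DTBM-SEGPHOS (2.2 mol %), (EtO)2MeSiH, t-BuOH, toluene, 0 °C
Reagents that add atoms: none
Why: Ligand-controlled CuH-catalysed asymmetric conjugate reduction of the β,β-disubstituted enoate sets C13 (S) by face-selective hydride delivery to the β-carbon, while the isolated terminal alkene is not reduced at 0 °C.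

**Step 8**
Reactants: 16 methyl (3S)-3-methylhept-6-enoate
Product: 18 methyl (3S)-3-methyl-6-oxohexanoate, via ozonide 17 (not isolated)
Conditions: O3, CH2Cl2, −78 °C; PPh3, −78→23 °C
Reagents that add atoms: ozone, [O-][O+]=O
Why: Ozonolysis of the only alkene with reductive work-up unmasks the C9 aldehyde, and the C13 centre is not epimerisable.

**Step 9**
Reactants: 18 methyl (3S)-3-methyl-6-oxohexanoate
Product: 19 methyl (3S)-7,7-dichloro-3-methylhept-6-enoate
Conditions: BrCCl3, PPh3, MeCN, 0→23 °C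
Reagents that add atoms: bromotrichloromethane, ClC(Cl)(Cl)Br
Why: Wittig-type dichloromethylenation with Ph3P=CCl2 generated in the flask converts the aldehyde into the gem-dichloroalkene needed for two successive stereodefined couplings.

**Step 10**
Reactants: 10 (2R)-2-[(4E)-7-iodo-4-methylhept-4-en-1-yl]-2-methyloxirane; 19 methyl (3S)-7,7-dichloro-3-methylhept-6-enoate
Product: 21 methyl (3S,6Z,10E)-7-chloro-3,11-dimethyl-14-[(2R)-2-methyloxiran-2-yl]tetradeca-6,10-dienoate, via alkylzinc iodide 20 (not isolated)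
Conditions: 10, Zn dust, LiCl, THF, 30 °C; then 19, Pd(DPEphos)Cl2 (5 mol %), THF/DMF, 23 °C
Reagents that add atoms: none
Why: LiCl-mediated zinc insertion gives the ester-compatible alkylzinc 20, and a Negishi coupling in which oxidative addition occurs at the C–Cl bond trans to the alkyl chain forms C7–C8 and places C7 trans to C11, the geometry that later makes the side chain equatorial at C9.

**Step 11**
Reactants: 21 methyl (3S,6Z,10E)-7-chloro-3,11-dimethyl-14-[(2R)-2-methyloxiran-2-yl]tetradeca-6,10-dienoate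
Product: 22 methyl (3S,6Z,10E)-3,11-dimethyl-14-[(2R)-2-methyloxiran-2-yl]-7-[(trimethylsilyl)methyl]tetradeca-6,10-dienoate
Conditions: Me3SiCH2ZnCl, Pd(t-Bu3P)2 (5 mol %), THF/NMP, 40 °C
Reagents that add atoms: (trimethylsilyl)methylzinc chloride, C[Si](C)(C)C[Zn]Cl
Why: A second Negishi coupling at the remaining hindered alkenyl chloride with a β-hydrogen-free silylmethylzinc and a bulky electron-rich Pd(0) catalyst proceeds with retention, giving the trisubstituted allylsilane with CH2SiMe3 cis to C11.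

**Step 12**
Reactants: 22 methyl (3S,6Z,10E)-3,11-dimethyl-14-[(2R)-2-methyloxiran-2-yl]-7-[(trimethylsilyl)methyl]tetradeca-6,10-dienoate
Product: 23 methyl (3S)-5-[(1S,4aR,5R,8aR)-5-(hydroxymethyl)-5,8a-dimethyl-2-methylidenedecahydronaphthalen-1-yl]-3-methylpentanoate
Conditions: MeAlCl2 (3 equiv), CH2Cl2, −78 °C; aq Rochelle salt
Reagents that add atoms: none
Why: Proposed new method: a Lewis-acid-promoted cation–olefin bicyclisation initiated at the tertiary carbon of an enantiopure 2,2-disubstituted terminal oxirane, in which the C5=C10 alkene attacks C4 anti to the Al-bound departing oxygen (SN2-like inversion, so the one glycidol-derived stereocentre becomes quaternary C4 and its CH2O arm is left as the free CH2OH with no oxygen on C3), the chair–chair fold that keeps the CH2O–Al arm equatorial and the methyl axial relays this to C5, C10 and C9 (trans-decalin, 9β side chain from the allylsilane geometry), and β-silyl cation collapse gives only the 8(17)-alkene; the closest known reaction type is the Lewis-acid bicyclisation of trisubstituted 2,3-epoxy polyenes with allylsilane termination, the new element being the exocyclic 2,2-disubstituted epoxide as a chirality-transferring initiator.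

**Step 13**
Reactants: 23 methyl (3S)-5-[(1S,4aR,5R,8aR)-5-(hydroxymethyl)-5,8a-dimethyl-2-methylidenedecahydronaphthalen-1-yl]-3-methylpentanoate
Product: 24 (3S)-5-[(1S,4aR,5R,8aR)-5-(hydroxymethyl)-5,8a-dimethyl-2-methylidenedecahydronaphthalen-1-yl]-3-methylpentanoic acid
Conditions: LiOH·H2O, THF/MeOH/H2O, 23 °C; then 1 M HCl to pH 3
Reagents that add atoms: lithium hydroxide, [Li+].[OH-]
Why: Saponification of the unhindered methyl ester, with no epimerisable centre next to the carboxyl group and a base-stable exocyclic alkene.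

**Step 14**
Reactants: 24 (3S)-5-[(1S,4aR,5R,8aR)-5-(hydroxymethyl)-5,8a-dimethyl-2-methylidenedecahydronaphthalen-1-yl]-3-methylpentanoic acid
Product: 26 (3S)-5-[(1S,4aR,5R,8aR)-5-(acetoxymethyl)-5,8a-dimethyl-2-methylidenedecahydronaphthalen-1-yl]-3-methylpentanoic acid, via mixed anhydride 25 (not isolated)
Conditions: Ac2O, pyridine, DMAP (cat.), CH2Cl2, 23 °C; then H2O/pyridine, 23 °C
Reagents that add atoms: acetic anhydride, CC(=O)OC(C)=O
Why: DMAP-catalysed acetylation of the neopentyl primary alcohol, in which the carboxyl group is transiently converted into mixed anhydride 25 and returned as the free acid by the aqueous pyridine quench.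

**Compound list**
1 | [(2S)-2-methyloxiran-2-yl]methanol ((S)-2-methylglycidol) | C[C@]1(CO)CO1 | starting material
2 | [(2R)-2-methyloxiran-2-yl]methyl 4-methylbenzenesulfonate | C[C@]1(COS(=O)(=O)c2ccc(C)cc2)CO1 | intermediate
3 | (2R)-2-hydroxy-2-methylpent-4-en-1-yl 4-methylbenzenesulfonate (present as its magnesium alkoxide) | C[C@](O)(COS(=O)(=O)c1ccc(C)cc1)CC=C | intermediate (not isolated)
4 | (2R)-2-methyl-2-(prop-2-en-1-yl)oxirane | C[C@@]1(CC=C)CO1 | intermediate
5 | pent-3-yn-1-ol | CC#CCCO | starting material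
6 | O-zirconated (E)-alkenylzirconocene chloride from syn addition of Cp2Zr(H)Cl to 5 (Zr on the methyl-bearing carbon) | C/C(=C\CCO[Zr](Cl)(C1C=CC=C1)C1C=CC=C1)[Zr](Cl)(C1C=CC=C1)C1C=CC=C1 | intermediate (not isolated)
7 | (3E)-4-iodopent-3-en-1-ol | C/C(I)=C\CCO | intermediate
8 | 9-{3-[(2R)-2-methyloxiran-2-yl]propyl}-9-borabicyclo[3.3.1]nonane | C[C@@]1(CCCB2C3CCCC2CCC3)CO1 | intermediate (not isolated)
9 | (3E)-4-methyl-7-[(2R)-2-methyloxiran-2-yl]hept-3-en-1-ol | C[C@@]1(CCC/C(C)=C/CCO)CO1 | intermediate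
10 | (2R)-2-[(4E)-7-iodo-4-methylhept-4-en-1-yl]-2-methyloxirane | C[C@@]1(CCC/C(C)=C/CCI)CO1 | intermediate
11 | methyl but-2-ynoate | CC#CC(=O)OC | starting material
12 | but-3-en-1-ylmagnesium bromide | C=CCC[Mg]Br | starting material
13 | but-3-en-1-ylcopper(I) (MgBrI complex) | C=CCC[Cu] | intermediate (not isolated)
14 | methyl (2Z)-2-cuprio-3-methylhepta-2,6-dienoate | C=CCC/C(C)=C(\[Cu])C(=O)OC | intermediate (not isolated)
15 | methyl (2E)-3-methylhepta-2,6-dienoate | C=CCC/C(C)=C/C(=O)OC | intermediate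
16 | methyl (3S)-3-methylhept-6-enoate | C=CCC[C@H](C)CC(=O)OC | intermediate
17 | methyl (3S)-3-methyl-5-(1,2,4-trioxolan-3-yl)pentanoate | C1OC(CC[C@H](C)CC(=O)OC)OO1 | intermediate (not isolated)
18 | methyl (3S)-3-methyl-6-oxohexanoate | O=CCC[C@H](C)CC(=O)OC | intermediate
19 | methyl (3S)-7,7-dichloro-3-methylhept-6-enoate | ClC(Cl)=CCC[C@H](C)CC(=O)OC | intermediate
20 | iodo{(3E)-4-methyl-7-[(2R)-2-methyloxiran-2-yl]hept-3-en-1-yl}zinc | C[C@@]1(CCC/C(C)=C/CC[Zn]I)CO1 | intermediate (not isolated)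
21 | methyl (3S,6Z,10E)-7-chloro-3,11-dimethyl-14-[(2R)-2-methyloxiran-2-yl]tetradeca-6,10-dienoate | C[C@@]1(CCC/C(C)=C/CC/C(Cl)=C/CC[C@H](C)CC(=O)OC)CO1 | intermediate
22 | methyl (3S,6Z,10E)-3,11-dimethyl-14-[(2R)-2-methyloxiran-2-yl]-7-[(trimethylsilyl)methyl]tetradeca-6,10-dienoate | C[C@@]1(CCC/C(C)=C/CC/C(C[Si](C)(C)C)=C/CC[C@H](C)CC(=O)OC)CO1 | intermediate
23 | methyl (3S)-5-[(1S,4aR,5R,8aR)-5-(hydroxymethyl)-5,8a-dimethyl-2-methylidenedecahydronaphthalen-1-yl]-3-methylpentanoate | C=C1CC[C@H]2[C@](C)(CO)CCC[C@]2(C)[C@H]1CC[C@H](C)CC(=O)OC | intermediate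
24 | (3S)-5-[(1S,4aR,5R,8aR)-5-(hydroxymethyl)-5,8a-dimethyl-2-methylidenedecahydronaphthalen-1-yl]-3-methylpentanoic acid | C=C1CC[C@H]2[C@](C)(CO)CCC[C@]2(C)[C@H]1CC[C@H](C)CC(=O)O | intermediate
25 | acetic (3S)-5-[(1S,4aR,5R,8aR)-5-(acetoxymethyl)-5,8a-dimethyl-2-methylidenedecahydronaphthalen-1-yl]-3-methylpentanoic anhydride | C=C1CC[C@H]2[C@](C)(COC(C)=O)CCC[C@]2(C)[C@H]1CC[C@H](C)CC(=O)OC(C)=O | intermediate (not isolated)
26 | (3S)-5-[(1S,4aR,5R,8aR)-5-(acetoxymethyl)-5,8a-dimethyl-2-methylidenedecahydronaphthalen-1-yl]-3-methylpentanoic acid (CNP0346003.1) | C=C1CC[C@H]2[C@](C)(COC(C)=O)CCC[C@]2(C)[C@H]1CC[C@H](C)CC(=O)O | target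

**Step count and risks**
Total step count: 14. Longest linear sequence: 9 steps (1, 2, 4, 5, 10, 11, 12, 13, 14; the eastern branch 6, 7, 8, 9 followed by 10–14 is equally long).

The three steps most likely to fail are 12, 10 and 11.

Step 12 (the proposed new step). The risks are Meinwald rearrangement of the 2,2-disubstituted oxirane to an aldehyde, partial SN1 ionisation with loss of stereospecificity, and only modest preference for the CH2O-equatorial fold, which would give a separable C4-epimeric diastereomer. The fallback uses known chemistry only, sets out from 7 and 19 and comes back at 23. It moves the initiating oxygen onto C3, so that the initiator is a classical trisubstituted 2,3-epoxide from a Sharpless epoxidation, and removes the extra C3 hydroxyl afterwards. Commercial (2E)-2-methylpenta-2,4-dienoic acid is reduced (LiAlH4, Et2O, 0 °C) to (2E)-2-methylpenta-2,4-dien-1-ol F1. Sharpless asymmetric epoxidation (Ti(OiPr)4, L-(+)-diethyl tartrate, t-BuOOH, 4 Å MS, CH2Cl2, −20 °C) gives the vinyl epoxy alcohol F2, which is silylated (TBSCl, imidazole) to the silyl ether F3. 9-BBN gives the alkylborane F4, which is coupled with 7 as in step 4 to the alcohol F5 and iodinated as in step 5 to the iodide F6. Zinc insertion gives the alkylzinc iodide F7, which is coupled with 19 as in step 10 to the chloro diene F8 and silylmethylated as in step 11 to the epoxy allylsilane F9. MeAlCl2 (CH2Cl2, −78 °C) then effects the established trisubstituted-epoxide bicyclisation, in which the ring oxygen stays on C3 and the E-geometry of the former allylic alcohol fixes CH2OTBS equatorial, to give the 3β-hydroxy decalin F10. PhOC(S)Cl/DMAP gives the thionocarbonate F11, Bu3SnH/AIBN (Barton–McCombie, toluene, 90 °C) gives the deoxygenated silyl ether F12, and TBAF (THF) releases 23.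

Step 10. The risks are attack of the Lewis-acidic zinc species on the oxirane and incomplete trans-selectivity or over-alkylation. The fallback sets out from 10 and 18 and comes back at 22; it moves the union from zinc to boron and to the more reactive dibromide. Aldehyde 18 with CBr4/PPh3 (CH2Cl2, 0 °C) gives the gem-dibromoalkene F13. Iodide 10 is converted by iodine–lithium exchange (t-BuLi, Et2O, −78 °C) and B-methoxy-9-BBN into the lithium borinate F14. A trans-selective B-alkyl Suzuki–Miyaura mono-coupling of F14 with F13 (Pd(dppf)Cl2, K3PO4 aq, DMF, 23 °C) gives the (Z)-bromo diene F15, whose alkenyl bromide is silylmethylated at 23 °C (Me3SiCH2ZnCl, Pd(t-Bu3P)2) to give 22.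

Step 11. The risks are sluggish coupling or isomerisation at the hindered alkenyl chloride and prolonged exposure of the oxirane to zinc at 40 °C. The fallback sets out from 21 and comes back at 22; it reverses the polarity of the C8–C17 bond formation and removes zinc. Miyaura borylation of 21 (B2pin2, Pd2dba3/XPhos, KOAc, dioxane, 80 °C) gives the alkenyl boronate F16, which is coupled with (iodomethyl)trimethylsilane (Pd(dppf)Cl2, K3PO4 aq, THF, 50 °C) to give 22.

**Further compounds**
F1 | step 12 | (2E)-2-methylpenta-2,4-dien-1-ol | C=C/C=C(\C)CO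
F2 | step 12 | [(2S,3S)-3-ethenyl-2-methyloxiran-2-yl]methanol | C[C@@]1(CO)O[C@H]1C=C
F3 | step 12 | tert-butyl{[(2S,3S)-3-ethenyl-2-methyloxiran-2-yl]methoxy}dimethylsilane | C[C@@]1(CO[Si](C)(C)C(C)(C)C)O[C@H]1C=C
F4 | step 12 | 9-{2-[(2S,3S)-3-({[tert-butyl(dimethyl)silyl]oxy}methyl)-3-methyloxiran-2-yl]ethyl}-9-borabicyclo[3.3.1]nonane | C[C@@]1(CO[Si](C)(C)C(C)(C)C)O[C@H]1CCB2C3CCCC2CCC3
F5 | step 12 | (3E)-6-[(2S,3S)-3-({[tert-butyl(dimethyl)silyl]oxy}methyl)-3-methyloxiran-2-yl]-4-methylhex-3-en-1-ol | C[C@@]1(CO[Si](C)(C)C(C)(C)C)O[C@H]1CC/C(C)=C/CCO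
F6 | step 12 | tert-butyl({(2S,3S)-3-[(3E)-6-iodo-3-methylhex-3-en-1-yl]-2-methyloxiran-2-yl}methoxy)dimethylsilane | C[C@@]1(CO[Si](C)(C)C(C)(C)C)O[C@H]1CC/C(C)=C/CCI
F7 | step 12 | alkylzinc iodide of F6 (Zn in place of I) | C[C@@]1(CO[Si](C)(C)C(C)(C)C)O[C@H]1CC/C(C)=C/CC[Zn]I
F8 | step 12 | methyl (3S,6Z,10E)-13-[(2S,3S)-3-({[tert-butyl(dimethyl)silyl]oxy}methyl)-3-methyloxiran-2-yl]-7-chloro-3,11-dimethyltrideca-6,10-dienoate | C[C@@]1(CO[Si](C)(C)C(C)(C)C)O[C@H]1CC/C(C)=C/CC/C(Cl)=C/CC[C@H](C)CC(=O)OC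
F9 | step 12 | methyl (3S,6Z,10E)-13-[(2S,3S)-3-({[tert-butyl(dimethyl)silyl]oxy}methyl)-3-methyloxiran-2-yl]-3,11-dimethyl-7-[(trimethylsilyl)methyl]trideca-6,10-dienoate | C[C@@]1(CO[Si](C)(C)C(C)(C)C)O[C@H]1CC/C(C)=C/CC/C(C[Si](C)(C)C)=C/CC[C@H](C)CC(=O)OC
F10 | step 12 | methyl (13S)-18-{[tert-butyl(dimethyl)silyl]oxy}-3β-hydroxylabd-8(17)-en-15-oate | C=C1CC[C@H]2[C@](C)(CO[Si](C)(C)C(C)(C)C)[C@@H](O)CC[C@]2(C)[C@H]1CC[C@H](C)CC(=O)OC
F11 | step 12 | 3-O-(phenoxycarbonothioyl) derivative of F10 | C=C1CC[C@H]2[C@](C)(CO[Si](C)(C)C(C)(C)C)[C@@H](OC(=S)Oc3ccccc3)CC[C@]2(C)[C@H]1CC[C@H](C)CC(=O)OC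
F12 | step 12 | methyl (13S)-18-{[tert-butyl(dimethyl)silyl]oxy}labd-8(17)-en-15-oate | C=C1CC[C@H]2[C@](C)(CO[Si](C)(C)C(C)(C)C)CCC[C@]2(C)[C@H]1CC[C@H](C)CC(=O)OC
F13 | step 10 | methyl (3S)-7,7-dibromo-3-methylhept-6-enoate | BrC(Br)=CCC[C@H](C)CC(=O)OC
F14 | step 10 | lithium 9-methoxy-9-{(3E)-4-methyl-7-[(2R)-2-methyloxiran-2-yl]hept-3-en-1-yl}-9-boranuidabicyclo[3.3.1]nonane | C[C@@]1(CCC/C(C)=C/CC[B-]2(OC)C3CCCC2CCC3)CO1.[Li+]
F15 | step 10 | methyl (3S,6Z,10E)-7-bromo-3,11-dimethyl-14-[(2R)-2-methyloxiran-2-yl]tetradeca-6,10-dienoate | C[C@@]1(CCC/C(C)=C/CC/C(Br)=C/CC[C@H](C)CC(=O)OC)CO1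
F16 | step 11 | methyl (3S,6E,10E)-3,11-dimethyl-14-[(2R)-2-methyloxiran-2-yl]-7-(4,4,5,5-tetramethyl-1,3,2-dioxaborolan-2-yl)tetradeca-6,10-dienoate | C[C@@]1(CCC/C(C)=C/CC/C(B2OC(C)(C)C(C)(C)O2)=C/CC[C@H](C)CC(=O)OC)CO1
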